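I started from what should not change: substrate that leaves reappears as product, and at 40.0 min the maple run read 60 % substrate and 38 % product, a sum of 98.0 %, within the scatter. So I needed to follow one fraction, the substrate left.

| setting | alder | maple | oak | south-east | north |
|---|---|---|---|---|---|
| substrate | 1 M | 1 M | 1 M | 1.0 M | 1.0 M |
| partner | 1.05 M | 1.05 M | 1.5 M | 3.00 M | 1.05 M |
| scavenger | 0.40 M | 1.4 M | 1.2 M | 0.300 M | 1.20 M |
| temperature | 25 °C | 40 °C | 25 °C | 40 °C | 40 °C |
| remark | run made earlier | run made earlier | run made earlier |  |  |
| time |  |  |  | 2.5 h | 2.5 h |

alder run (percent of the substrate charged)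

| time / h | product / % | substrate / % |
|---|---|---|
| 0.417 | 12 | 89 |
| 0.833 | 13 | 87 |
| 1.33 | 18 | 80 |
| 2.00 | 28 | 72 |
| 3.00 | 32 | 64 |

maple run (percent of the substrate charged)

| time / min | product / % | substrate / % |
|---|---|---|
| 5.00 | 5 | 95 |
| 15.0 | 21 | 81 |
| 25.0 | 25 | 74 |
| 40.0 | 38 | 60 |
| 60.0 | 47 | 50 |
| 80.0 | 51 | 49 |

oak run (percent of the substrate charged)

| time / h | product / % | substrate / % |
|---|---|---|
| 0.200 | 2 | 95 |
| 0.417 | 9 | 92 |
| 0.667 | 18 | 87 |
| 1.33 | 26 | 72 |
| 3.00 | 48 | 49 |

(readings scatter by 2 percentage points)

* the winner by amount of product, in percent of the substrate charged; "neither" if no more than 2 percentage points parts them (south-east / north / neither)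
* how much product is there at the end, in percent of the substrate charged: south-east
* how much product is there at the end, in percent of the substrate charged: north



At 1.33 h oak had lost 1.40 times what alder had lost, with 1.43 times its partner and 3.00 times its scavenger, so I took the loss to follow partner. I therefore carried a partner clock: the time in which substrate falls to half when partner is charged equal to substrate. I read it from maple at 40.0 min, a run at the 40 °C of both new flasks, treating that run's charges as equal, and got 1.00 h.

North has nearly equal charges, so the fraction left after 2.5 h is the clock over the clock plus the time, 28.6 %, and product is 71.4 %.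

South-east has partner in excess, so I shortened the clock in proportion, to 0.333 h, a pseudo-first-order decay. That was my weak link: it held partner at its charge, and partner is consumed. Reforged at the partner that remains after one substrate charge is taken off it, the clock becomes 0.500 h, and product is 99.3 %. The scavenger in south-east is 30.0 % of the substrate charge, and alder's last product reading, 32 %, stayed short of its scavenger at 40.0 %, so alder did not test that limit. I committed to south-east ahead of north.

The forecast named north, with 33 % for south-east and 62 % for north, and said of its south-east figure: “This is an inference, not something the data show”. The flasks gave 93.5 % in south-east and 69.1 % in north, so south-east won.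

    substrate + partner ⇌ product + released group (K = 0.940, k = 2.30 × 10⁻⁴ M⁻¹ s⁻¹, Ea = 78.0 kJ mol⁻¹, ΔH = −53.0 kJ mol⁻¹)
    partner + released group ⇌ idle adduct, settled at all times (K = 4.90 M⁻¹, ΔH = −43.0 kJ mol⁻¹)
    scavenger + released group → scavenged by-product (k = 0.0270 M⁻¹ s⁻¹, Ea = 61.0 kJ mol⁻¹)
    (constants at 40 °C)

South-east went past its scavenger: at 2.50 h it held product 93.5 %, scavenger 0 %, scavenged by-product 0.300 M and idle adduct 0.559 M. Its 2.5 h spanned 5.00 reforged clocks, and taking away the difference in partner, the largest single effect, lowers south-east from 93.5 % to 58.9 %. In the neighbour of south-east charged with 0.40 M substrate, unbound partner ended at 83 % of its charge, so I used the full-charge clock of 0.333 h; it gives 99.9 %, and that flask holds 99.1 %.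

Readings and results stem from a simulated flask from invented constants.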